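## Analysis of the target

Compound 20 has a single ring, an oxolane (O1, C2–C5). C2 carries a 4-hydroxy-3-methoxyphenyl group, C3 a CH2O arm acylated by (R)-2-methylbutanoic acid, C4 a 4-hydroxy-3-methoxybenzyl group, and C5 is an unsubstituted CH2. The ring descriptors are (2R,3S,4S): the C2 aryl group is trans to the C3 arm, and the C3 and C4 arms are cis to each other (a lariciresinol-type pattern). The fourth stereocentre, (R) in the acyl chain, is remote from the ring, cannot be induced by it and must be brought in intact.

The sensitive groups are:
- the C2–O1 bond, a benzylic ether activated by a para oxygen (acid-labile, open to hydrogenolysis, and prone to quinone-methide ring opening once the phenol is free);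
- two guaiacol-type phenols, which oxidise easily and compete for acylating agents;
- an ester with an enolisable α-stereocentre.

The synthesis is hard for three reasons. The cis C3/C4 relation sits next to a trans C2/C3 relation. The two one-carbon arms must be told apart, one ending as CH2O-ester and the other as CH2-aryl. The acyl group must end up on the aliphatic oxygen only.

The strategy rests on one feature: the exocyclic carbons on C3 and C4 lie on one face of the oxolane and the C2 aryl group on the other. Both exocyclic C–C bonds can therefore come from one two-carbon reagent added across a C3=C4 double bond of a 2-aryl-2,5-dihydrofuran, from the face opposite the aryl group.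

## Retrosynthetic reasoning

**20 back to 19.** The last operation is a hydrogenolysis that cuts three benzylic C–O bonds of 19: the two aryl benzyl ethers and the benzylic acyloxy group on the C4 arm. The phenols thus stay masked through every basic and organometallic step, and the oxygen left by the aryl addition leaves together with the protecting groups. No separate deoxygenation is needed, and no free phenol ever competes with the aliphatic alcohol for the acyl group. The forward reaction has to spare the fourth benzylic C–O bond, C2–O1.

**19 back to 17 and 18.** Both ester C–O bonds are cut. Acylating both hydroxyls of diol 17 with acid 18 removes the need to distinguish the primary from the secondary alcohol: the primary ester is the one 20 keeps, and the benzylic ester is the leaving group of the last step. The coupling must not enolise the α-centre of 18.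

**17 back to 13 and 15.** The bond between the exocyclic carbon on C4 and its aryl ring is cut. That carbon is at the aldehyde level in lactol 13, which opens to hydroxy aldehyde 16 under the reaction conditions; Grignard reagent 15 is made from bromide 14. The cut is made here, and not between C4 and its exocyclic carbon, because that bond belongs to the key step. The lactol keeps the cis aldehyde from epimerising until the organometallic consumes it.

**13 back to 11 and 10.** The lactol C–O bonds are cut to a hydroxymethyl group on C3 and a dichloromethyl group on C4, a latent aldehyde; chloro ether 12 lies on the way. Alcohol 11 comes from ester 10 by reduction. Reducing before unmasking is deliberate: the neighbouring hydroxyl assists the ionisation, and the aldehyde never sits beside an ester that an aryl nucleophile could also attack.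

**10 back to 9.** The ester carbon on C3 and the CHCl2 carbon on C4 are reconnected to the dichlorocyclobutanone 9. The forward haloform-type cleavage is what differentiates the arms: one leaves the ring at the acid level and the other at the aldehyde level, and they are still cis because they were tied into a four-membered ring.

**9 back to 6 and 8.** This is the key disconnection: the bonds C3–C(=O) and C4–CCl2 are cut together, and ketene 8 is generated from acid chloride 7. The cut takes the target back to a flat alkene with a single stereocentre. The forward cycloaddition must add to the face anti to the aryl group, with the carbonyl carbon on C3.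

**6 back to 4 and 5.** The C2–aryl bond is cut. An asymmetric Heck arylation puts the aryl group on the oxygen-bearing alkene carbon of 5 and moves the double bond to C3=C4, exactly where the cycloaddition needs it. The catalyst sets C2, the only centre not relayed from another.

**4 back to 3, 2 and 1.** The aryl C–O bond of triflate 4 leads to phenol 3, and that to aldehyde 1 through formate 2. Aldehyde 1 is cheap and already carries the protected guaiacyl pattern.

## Alternatives that were turned down

**Alternative 1:** The ring bond C2–C3 and the bond from C4 to its benzylic CH2 are cut, and the oxolane is traded for a γ-lactone. Dithiane A2, as its 2-lithio derivative, adds to the β-carbon of the cellulose-derived butenolide A1 anti to the trityloxymethyl group. The lactone enolate is then alkylated by benzylic bromide A3 trans to the new substituent, giving A4.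
- For it: both bonds come from very dependable enolate chemistry. Each arm comes from its own reagent, so there is no doubt which arm bears the aryl group. The absolute configuration is taken from the chiral pool. The trans lactone translates into the cis C3/C4 arms once the carbons are re-dealt into the oxolane (the lactone carbonyl becomes C5, the γ-carbon becomes the C3 arm).
- Against it: A4 contains the wrong ring. Reaching 20 needs lactone reduction, detritylation, glycol cleavage that discards a carbon, reduction, dithiane hydrolysis, ketone reduction and cyclo-etherification. Three hydroxyls must be told apart so that only the C3 arm is acylated. C2 is fixed only at the end, by an ionising ring closure at an electron-rich benzylic centre.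
- Comparison: on the reliability of the individual C–C bond formations and on arm differentiation this alternative is the stronger one. The chosen route instead makes both exocyclic bonds on the final ring in one step with C2 already in place, excises no carbon, and is shorter (ten steps against an estimated thirteen or more).

**Alternative 2:** Only O1–C2 is cut. The precursor is A5, the mono-ester of a C2-symmetric 2,3-dibenzylbutane-1,4-diol. Its free primary hydroxyl is converted into an alkoxy radical under hypoiodite-type conditions. The radical abstracts a hydrogen from the benzylic CH2 five atoms away through a six-membered transition state; oxidation of the benzylic radical and capture by the same oxygen closes the oxolane to A6, one debenzylation short of 20.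
- For it: the hidden symmetry makes the mono-acylation unambiguous. The acyl group is in place before the ring exists, so neither phenol/alcohol nor arm differentiation arises. The cis C3/C4 arrangement follows from the threo diol. After the diol, the sequence is the shortest of all; on step economy this alternative beats the chosen route.
- Against it: C2 is created in the key step with only a conformational preference for 2,3-trans to control it. The radical and oxidative conditions meet two electron-rich arenes. The primary alkoxy radical can fragment with loss of one carbon. The C2–H of the product is more activated than the C–H that had to be broken, which invites over-oxidation. The enantiopure symmetric diol still needs its own asymmetric synthesis.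
- Comparison: the chosen strategy offers a ring-forming step whose outcome is fixed by geometry (cis fusion, anti to the aryl group) and a C2 centre set beforehand by a catalyst, at the price of more functional-group steps afterwards.

**Alternative 3:** C2–C3 and C4–C5 are cut, so the oxolane is assembled from a C2–O1–C5 carbonyl ylide and a C3=C4 alkene. Fluoride-induced desilylation of the α-chloro ether A8 releases the aryl-substituted ylide, which adds to the menthyloxybutenolide A7 anti to the menthyloxy group to give the cis-fused bicyclic lactone A9.
- For it: it is the most convergent plan, with the ring and all three ring stereocentres made in one step. A9 already has its arms at different oxidation levels (lactone carbonyl on C3, acetal carbon on C4). The chosen route reaches that differentiation only after cutting the cyclobutanone (compare A9 with lactol 13). On convergence and arm differentiation the alternative is as strong or stronger.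
- Against it: the unstabilised ylide has two termini of similar reactivity, so its orientation on the butenolide is not dictated, and the aryl group must in addition end up exo. Two selectivities beyond the facial one must hold at once, and a wrong orientation puts the aryl group on the wrong ring carbon beyond repair. A8 is the α-chloro ether of a strongly donor-substituted benzaldehyde and would ionise on handling. The auxiliary is stoichiometric.
- Comparison: the chosen strategy separates the tasks. C2 comes from an asymmetric Heck reaction of a stable triflate. The cycloaddition then has to answer only one facial and one regiochemical question, and a regiochemical error can be absorbed by exchanging the roles of the arms.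

Key step: step 4

Remark: the lactol carbon of 13 and the carbinol carbon of 17 and 19 form as epimer mixtures and are left undefined because that carbon is CH2 in 20; the (S)-configured PHOX ligand is taken to deliver the (R)-dihydrofuran as it does with simpler aryl triflates, and the mirror-image ligand would be used otherwise.

## Route

Step 1
Reactants: 1 4-(benzyloxy)-3-methoxybenzaldehyde (O-benzylvanillin)
Product: 3 4-(benzyloxy)-3-methoxyphenol, via aryl formate 2 (not isolated)
Conditions: mCPBA, CH2Cl2, 0 → 23 °C; then K2CO3 (cat.), MeOH, 23 °C
Reagents that add atoms: mCPBA (3-chloroperoxybenzoic acid), O=C(OO)c1cccc(Cl)c1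
Why: Dakin-type oxidation run as a Baeyer–Villiger reaction: in the peracid adduct the electron-rich aryl group migrates to oxygen to give formate 2, which mild methanolysis cleaves to phenol 3; the benzyl and methyl ethers are inert.

Step 2
Reactants: 3 4-(benzyloxy)-3-methoxyphenol
Product: 4 4-(benzyloxy)-3-methoxyphenyl trifluoromethanesulfonate
Conditions: Tf2O, pyridine, CH2Cl2, 0 °C
Reagents that add atoms: triflic anhydride (Tf2O), O=S(=O)(OS(=O)(=O)C(F)(F)F)C(F)(F)F
Why: O-sulfonylation of the phenol; the triflate is the pseudohalide that sends the following Heck reaction through the cationic pathway needed for high enantioselectivity.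

Step 3
Reactants: 4 4-(benzyloxy)-3-methoxyphenyl trifluoromethanesulfonate; 5 2,3-dihydrofuran (excess)
Product: 6 (2R)-2-[4-(benzyloxy)-3-methoxyphenyl]-2,5-dihydrofuran
Conditions: Pd2(dba)3 (1.5 mol %), (S)-t-Bu-PHOX (6 mol %), i-Pr2NEt, THF, 70 °C
Reagents that add atoms: none
Why: Asymmetric Heck arylation: oxidative addition of 4 to zerovalent palladium gives a cationic arylpalladium–PHOX complex that inserts the enol ether double bond of 5 with the aryl group going to the oxygen-bearing carbon; β-hydride elimination away from that carbon followed by fast alkene release, typical of P,N ligands, leaves the 2,5-dihydro isomer. C2 is the only new stereocentre and is set (R) by the chiral ligand, which selects the enantioface of 5 in the insertion.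

Step 4
Reactants: 6 (2R)-2-[4-(benzyloxy)-3-methoxyphenyl]-2,5-dihydrofuran; 7 trichloroacetyl chloride
Product: 9 (1S,4R,5R)-4-[4-(benzyloxy)-3-methoxyphenyl]-7,7-dichloro-3-oxabicyclo[3.2.0]heptan-6-one (cis-fused; ketone carbon on the bridgehead next to the aryl-bearing carbon; aryl trans to the four-membered ring), via dichloroketene 8 (not isolated)
Conditions: Zn(Cu), Et2O/DME, slow addition of 7, 20–30 °C, sonication
Reagents that add atoms: none
Why: Zinc reduces 7 to ketene 8, which is consumed as it forms. Ketene 8 adds to the C3=C4 bond of 6 through the orthogonal, asynchronous (2+2) transition state of ketene–alkene cycloadditions (formally suprafacial on the alkene and antarafacial on the ketene), the electrophilic carbonyl carbon bonding first. The closest known reactions are the additions of dichloroketene to cyclopentene, cyclohexene and the parent 2,5-dihydrofuran, which give the corresponding cis-fused dichlorocyclobutanones. The cyclobutanone is the only ring formed; it closes intermolecularly by cycloaddition with both new bonds on one face of the cis-alkene, so the ring fusion at the two new stereocentres (oxolane C3 and C4) is necessarily cis. Their absolute configuration is controlled by the C2 aryl group: the ketene approaches the face anti to it, which places the four-membered ring trans to the aryl group. The step also needs regioselectivity, with the carbonyl carbon bonding to C3: this should be favoured because the positive charge that builds up on the other alkene carbon is less destabilised at C4 (next to CH2–O) than at C3 (next to the carbon bearing both oxygen and aryl), and because the bulky CCl2 terminus avoids the more hindered C3. DME ties up ZnCl2 so that the acid-sensitive allylic benzylic ether and the electron-rich ring are not attacked.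

Step 5
Reactants: 9 (1S,4R,5R)-4-[4-(benzyloxy)-3-methoxyphenyl]-7,7-dichloro-3-oxabicyclo[3.2.0]heptan-6-one
Product: 10 methyl (2R,3R,4S)-2-[4-(benzyloxy)-3-methoxyphenyl]-4-(dichloromethyl)oxolane-3-carboxylate
Conditions: NaOMe (cat.), MeOH/THF, −20 → 0 °C; AcOH quench
Reagents that add atoms: methanol (delivered as methoxide), CO
Why: Haloform-type cleavage of an α,α-dichlorocyclobutanone: methoxide adds to the strained, inductively activated carbonyl and the tetrahedral adduct breaks the C(O)–CCl2 bond towards the chlorine-stabilised carbanion, which methanol protonates, regenerating methoxide. No bond to a stereocentre is broken, so the arms stay cis; catalytic base at low temperature avoids enolisation of the new ester, which could epimerise C3 or eliminate O1.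

Step 6
Reactants: 10 methyl (2R,3R,4S)-2-[4-(benzyloxy)-3-methoxyphenyl]-4-(dichloromethyl)oxolane-3-carboxylate
Product: 11 [(2R,3S,4S)-2-[4-(benzyloxy)-3-methoxyphenyl]-4-(dichloromethyl)oxolan-3-yl]methanol
Conditions: DIBAL-H (i-Bu2AlH), CH2Cl2, −78 → 0 °C; aq. potassium sodium tartrate
Reagents that add atoms: none
Why: Ester reduction by an aluminium hydride that leaves unactivated alkyl chlorides alone; it creates the CH2O arm of C3 and at the same time the neighbouring group that will unmask the aldehyde in the next step.

Step 7
Reactants: 11 [(2R,3S,4S)-2-[4-(benzyloxy)-3-methoxyphenyl]-4-(dichloromethyl)oxolan-3-yl]methanol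
Product: 13 (1S,5S,6R)-6-[4-(benzyloxy)-3-methoxyphenyl]-3,7-dioxabicyclo[3.3.0]octan-2-ol (cis-fused lactol; epimer mixture at C2), via bicyclic chloro ether 12 (not isolated)
Conditions: AgNO3, 2,6-lutidine, acetone/H2O, 23 → 50 °C, dark
Reagents that add atoms: water, O
Why: Silver-assisted solvolysis of a geminal dichloride with neighbouring-group participation: the cis hydroxymethyl oxygen closes a five-membered ring on the ionising carbon to give α-chloro ether 12, whose remaining chloride leaves through the oxocarbenium ion and is replaced by water. The lactol stores the aldehyde in a form that cannot enolise, so the cis C3/C4 relation is kept; lutidine holds the medium near neutral for the benzylic ether.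

Step 8
Reactants: 13 (1S,5S,6R)-6-[4-(benzyloxy)-3-methoxyphenyl]-3,7-dioxabicyclo[3.3.0]octan-2-ol; 14 1-(benzyloxy)-4-bromo-2-methoxybenzene (3 equiv)
Product: 17 [(2R,3S,4S)-2-[4-(benzyloxy)-3-methoxyphenyl]-4-{[4-(benzyloxy)-3-methoxyphenyl](hydroxy)methyl}oxolan-3-yl]methanol (epimer mixture at the carbinol carbon), via aryl Grignard reagent 15 (not isolated), via hydroxy aldehyde 16 (not isolated)
Conditions: 14, Mg, THF, 23 → 50 °C; then 13 added at −40 → 0 °C; H2O quench
Reagents that add atoms: none
Why: Grignard addition to a lactol: the first equivalent of 15 deprotonates 13 and opens it to the alkoxide of 16, and further 15 adds to the aldehyde faster than it can enolise at low temperature. The new carbinol centre forms without control, which does not matter because it becomes CH2 in step 10.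

Step 9
Reactants: 17 [(2R,3S,4S)-2-[4-(benzyloxy)-3-methoxyphenyl]-4-{[4-(benzyloxy)-3-methoxyphenyl](hydroxy)methyl}oxolan-3-yl]methanol; 18 (R)-2-methylbutanoic acid (3 equiv)
Product: 19 [(2R,3S,4S)-2-[4-(benzyloxy)-3-methoxyphenyl]-4-{[4-(benzyloxy)-3-methoxyphenyl][(2R)-2-methylbutanoyloxy]methyl}oxolan-3-yl]methyl (2R)-2-methylbutanoate
Conditions: EDC·HCl, DMAP (cat.), CH2Cl2, 0 → 23 °C
Reagents that add atoms: none
Why: Steglich-type carbodiimide esterification of both hydroxyls; the primary ester is the one kept in 20 and the benzylic ester is the leaving group of step 10, so no primary/secondary selection is needed. With only catalytic DMAP and no strong base the α-centre of the acyl group should not enolise.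

Step 10
Reactants: 19 [(2R,3S,4S)-2-[4-(benzyloxy)-3-methoxyphenyl]-4-{[4-(benzyloxy)-3-methoxyphenyl][(2R)-2-methylbutanoyloxy]methyl}oxolan-3-yl]methyl (2R)-2-methylbutanoate
Product: 20 [(2R,3S,4S)-2-(4-hydroxy-3-methoxyphenyl)-4-(4-hydroxy-3-methoxybenzyl)oxolan-3-yl]methyl (2R)-2-methylbutanoate (the target)
Conditions: H2 (1 atm), 10% Pd/C, EtOAc, 23 °C, stopped when the intermediates are consumed
Reagents that add atoms: none
Why: Catalytic hydrogenolysis: the two aryl benzyl ethers and the benzylic acyloxy C–O bond (directly, or through the para-quinone methide once the phenol is free) should cleave much faster than the dialkyl benzylic ether C2–O1 in a neutral, non-nucleophilic solvent. No stereocentre is touched.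

## Compound list

1 | 4-(benzyloxy)-3-methoxybenzaldehyde (O-benzylvanillin) | COc1cc(C=O)ccc1OCc1ccccc1 | starting material
2 | 4-(benzyloxy)-3-methoxyphenyl formate | COc1cc(OC=O)ccc1OCc1ccccc1 | intermediate
3 | 4-(benzyloxy)-3-methoxyphenol | COc1cc(O)ccc1OCc1ccccc1 | intermediate
4 | 4-(benzyloxy)-3-methoxyphenyl trifluoromethanesulfonate | COc1cc(OS(=O)(=O)C(F)(F)F)ccc1OCc1ccccc1 | intermediate
5 | 2,3-dihydrofuran | C1=COCC1 | starting material
6 | (2R)-2-[4-(benzyloxy)-3-methoxyphenyl]-2,5-dihydrofuran | C1=C[C@H](c2ccc(OCc3ccccc3)c(OC)c2)OC1 | intermediate
7 | trichloroacetyl chloride | ClC(Cl)(Cl)C(Cl)=O | starting material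
8 | dichloroketene | O=C=C(Cl)Cl | intermediate
9 | (1S,4R,5R)-4-[4-(benzyloxy)-3-methoxyphenyl]-7,7-dichloro-3-oxabicyclo[3.2.0]heptan-6-one | O=C1[C@H]2[C@H](c3ccc(OCc4ccccc4)c(OC)c3)OC[C@H]2C1(Cl)Cl | intermediate
10 | methyl (2R,3R,4S)-2-[4-(benzyloxy)-3-methoxyphenyl]-4-(dichloromethyl)oxolane-3-carboxylate | COC(=O)[C@@H]1[C@H](C(Cl)Cl)CO[C@H]1c1ccc(OCc2ccccc2)c(OC)c1 | intermediate
11 | [(2R,3S,4S)-2-[4-(benzyloxy)-3-methoxyphenyl]-4-(dichloromethyl)oxolan-3-yl]methanol | OC[C@@H]1[C@H](C(Cl)Cl)CO[C@H]1c1ccc(OCc2ccccc2)c(OC)c1 | intermediate
12 | (1S,5S,6R)-6-[4-(benzyloxy)-3-methoxyphenyl]-2-chloro-3,7-dioxabicyclo[3.3.0]octane (epimer mixture at C2) | ClC1OC[C@@H]2[C@H]1CO[C@H]2c1ccc(OCc3ccccc3)c(OC)c1 | intermediate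
13 | (1S,5S,6R)-6-[4-(benzyloxy)-3-methoxyphenyl]-3,7-dioxabicyclo[3.3.0]octan-2-ol (epimer mixture at C2) | OC1OC[C@@H]2[C@H]1CO[C@H]2c1ccc(OCc3ccccc3)c(OC)c1 | intermediate
14 | 1-(benzyloxy)-4-bromo-2-methoxybenzene | COc1cc(Br)ccc1OCc1ccccc1 | starting material
15 | [4-(benzyloxy)-3-methoxyphenyl]magnesium bromide | COc1cc([Mg]Br)ccc1OCc1ccccc1 | intermediate
16 | (3S,4S,5R)-5-[4-(benzyloxy)-3-methoxyphenyl]-4-(hydroxymethyl)oxolane-3-carbaldehyde (formed as its magnesium alkoxide) | OC[C@@H]1[C@H](C=O)CO[C@H]1c1ccc(OCc2ccccc2)c(OC)c1 | intermediate
17 | [(2R,3S,4S)-2-[4-(benzyloxy)-3-methoxyphenyl]-4-{[4-(benzyloxy)-3-methoxyphenyl](hydroxy)methyl}oxolan-3-yl]methanol (epimer mixture at the carbinol carbon) | OC[C@@H]1[C@H](C(O)c2ccc(OCc3ccccc3)c(OC)c2)CO[C@H]1c1ccc(OCc2ccccc2)c(OC)c1 | intermediate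
18 | (R)-2-methylbutanoic acid | CC[C@@H](C)C(=O)O | starting material
19 | [(2R,3S,4S)-2-[4-(benzyloxy)-3-methoxyphenyl]-4-{[4-(benzyloxy)-3-methoxyphenyl][(2R)-2-methylbutanoyloxy]methyl}oxolan-3-yl]methyl (2R)-2-methylbutanoate (epimer mixture at the acyloxy-bearing carbon) | CC[C@@H](C)C(=O)OC[C@@H]1[C@H](C(OC(=O)[C@H](C)CC)c2ccc(OCc3ccccc3)c(OC)c2)CO[C@H]1c1ccc(OCc2ccccc2)c(OC)c1 | intermediate
20 | [(2R,3S,4S)-2-(4-hydroxy-3-methoxyphenyl)-4-(4-hydroxy-3-methoxybenzyl)oxolan-3-yl]methyl (2R)-2-methylbutanoate | CC[C@@H](C)C(=O)OC[C@@H]1[C@H](Cc2ccc(O)c(OC)c2)CO[C@H]1c1ccc(O)c(OC)c1 | target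

## Step count and least certain steps

Total: 10 steps. Longest linear sequence: 10 steps (1 to 20); 5, 7, 14 and 18 enter in steps 3, 4, 8 and 9.

**Step 4 (key step).** The most likely failure is poor regioselectivity: the electronic and steric bias between C3 and C4 is small, so a substantial part of the ketene may bond with its carbonyl carbon to C4. Two lesser risks are ionisation of the allylic benzylic C2–O1 bond by zinc salts and acylation of the ring oxygen followed by sigmatropic rearrangement; both are addressed by keeping the ketene concentration low and the zinc salt complexed.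

Fallback, from 6 back to 17, exchanging the roles of the arms. The cycloaddition is run as before and the regioisomeric cycloadduct F1 (carbonyl on C4, CCl2 on C3) is carried on. Methoxide opening as in step 5 should give the methyl ester F2, with the CHCl2 group now on C3. DIBAL-H at −78 °C, where O1 can chelate the aluminium hemiacetal, should stop at the aldehyde F3. Addition of 15 gives the benzylic carbinol F4. AgNO3 in aqueous acetone, as in step 7, closes the carbinol oxygen onto the CHCl2 carbon to give the aryl-substituted lactol F5. NaBH4 reduces F5 through its open form to diol 17.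

**Step 7.** The ionisation of a non-activated geminal dichloride may be too slow even with silver assistance. Loss of HCl to a chloroalkene, or acid-induced opening of the benzylic ether, could then take over.

Fallback, from 9 back to 17, avoiding the dichloromethyl group altogether. Zn/AcOH dechlorination gives the cyclobutanone F6. LDA with TMSCl present at −78 °C forms the silyl enol ether F7 on the CH2 side. Ozonolysis (O3, CH2Cl2/MeOH, −78 °C; Me2S) cuts the enol ether double bond to the cis acid–aldehyde, which closes to the hydroxy lactone F8. Excess 15 followed by mild acid gives the aryl lactone F9, and LiAlH4 reduces F9 to 17.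

**Step 10.** Hydrogenolytic opening of the oxolane at C2–O1 may compete with cleavage of the hindered benzylic ester, because both are para-oxygenated benzylic C–O bonds. The benzylic ester may also cleave incompletely.

Fallback, from 17 back to 20, taking the deoxygenation out of the hydrogenation. Acylation of 17 with one equivalent of 18 (EDC·HCl, catalytic DMAP, −20 °C) should give the primary mono-ester F10. Thiocarbonyldiimidazole converts the benzylic hydroxyl into the imidazolide F11. Barton–McCombie reduction (Bu3SnH, AIBN, toluene, 80 °C) gives F12, the bis(benzyl ether) of 20. A brief hydrogenolysis (H2, 10% Pd/C, EtOAc) then has only the two fast aryl benzyl ether cleavages left to perform and gives 20.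

**Step 3.** Oxidative addition of the electron-rich triflate to zerovalent palladium is slow, so catalyst decay, partial migration of the double bond into conjugation with oxygen, or insufficient enantioselectivity may result.

Fallback, from 1 back to 6, by ring-closing metathesis. Vinylmagnesium bromide adds to 1 to give the racemic carbinol F13. Lipase-mediated acylation (Candida antarctica lipase B, vinyl acetate) should convert the (R)-enantiomer into the acetate F14, which is separated from the unreacted enantiomer of F13. K2CO3/MeOH frees the (R)-carbinol F15. NaH and allyl bromide give the allyl ether F16, and ring-closing metathesis with the second-generation Grubbs catalyst gives 6.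

## Further compounds

F1 | step 4 | (1R,2R,5S)-2-[4-(benzyloxy)-3-methoxyphenyl]-7,7-dichloro-3-oxabicyclo[3.2.0]heptan-6-one (regioisomer of 9) | ClC2(Cl)[C@@H]1[C@H](C2=O)CO[C@H]1c1ccc(OCc3ccccc3)c(OC)c1
F2 | step 4 | methyl (3S,4R,5R)-5-[4-(benzyloxy)-3-methoxyphenyl]-4-(dichloromethyl)oxolane-3-carboxylate (regioisomer of 10) | ClC(Cl)[C@@H]1[C@H](C(=O)OC)CO[C@H]1c1ccc(OCc2ccccc2)c(OC)c1
F3 | step 4 | 5-[4-(benzyloxy)-3-methoxyphenyl]-4-(dichloromethyl)oxolane-3-carbaldehyde, ring configuration as in F2 | ClC(Cl)[C@@H]1[C@H](C=O)CO[C@H]1c1ccc(OCc2ccccc2)c(OC)c1
F4 | step 4 | [4-(benzyloxy)-3-methoxyphenyl]{5-[4-(benzyloxy)-3-methoxyphenyl]-4-(dichloromethyl)oxolan-3-yl}methanol, ring configuration as in F2, carbinol epimers | ClC(Cl)[C@@H]1[C@H](C(O)c2ccc(OCc3ccccc3)c(OC)c2)CO[C@H]1c1ccc(OCc2ccccc2)c(OC)c1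
F5 | step 4 | cis-fused 4,6-bis[4-(benzyloxy)-3-methoxyphenyl]-3,7-dioxabicyclo[3.3.0]octan-2-ol, lactol carbon on oxolane C3, epimers at C2 and C4 of the bicycle | OC2[C@@H]1[C@H](C(c3ccc(OCc4ccccc4)c(OC)c3)O2)CO[C@H]1c1ccc(OCc3ccccc3)c(OC)c1
F6 | step 7 | cis-fused 4-[4-(benzyloxy)-3-methoxyphenyl]-3-oxabicyclo[3.2.0]heptan-6-one (dechlorinated 9) | O=C2[C@@H]1[C@H](C2)CO[C@H]1c1ccc(OCc3ccccc3)c(OC)c1
F7 | step 7 | trimethylsilyl enol ether of F6 (C=C towards the former CH2) | C[Si](C)(C)OC=2[C@@H]1[C@H](C=2)CO[C@H]1c1ccc(OCc3ccccc3)c(OC)c1
F8 | step 7 | cis-fused 6-[4-(benzyloxy)-3-methoxyphenyl]-4-hydroxy-3,7-dioxabicyclo[3.3.0]octan-2-one (hydroxy lactone, carbonyl on oxolane C3, lactol epimers) | O=C2[C@@H]1[C@H](C(O)O2)CO[C@H]1c1ccc(OCc3ccccc3)c(OC)c1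
F9 | step 7 | cis-fused 4,6-bis[4-(benzyloxy)-3-methoxyphenyl]-3,7-dioxabicyclo[3.3.0]octan-2-one (aryl lactone, epimers at C4) | O=C2[C@@H]1[C@H](C(c3ccc(OCc4ccccc4)c(OC)c3)O2)CO[C@H]1c1ccc(OCc3ccccc3)c(OC)c1
F10 | step 10 | primary mono-(2R)-2-methylbutanoate of 17 | CC[C@@H](C)C(=O)OC[C@@H]1[C@H](C(O)c2ccc(OCc3ccccc3)c(OC)c2)CO[C@H]1c1ccc(OCc2ccccc2)c(OC)c1
F11 | step 10 | O-(imidazol-1-ylthiocarbonyl) derivative of F10 at the benzylic oxygen | CC[C@@H](C)C(=O)OC[C@@H]1[C@H](C(OC(=S)n2ccnc2)c2ccc(OCc3ccccc3)c(OC)c2)CO[C@H]1c1ccc(OCc2ccccc2)c(OC)c1
F12 | step 10 | bis(benzyl ether) of 20 | CC[C@@H](C)C(=O)OC[C@@H]1[C@H](Cc2ccc(OCc3ccccc3)c(OC)c2)CO[C@H]1c1ccc(OCc2ccccc2)c(OC)c1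
F13 | step 3 | racemic 1-[4-(benzyloxy)-3-methoxyphenyl]prop-2-en-1-ol | C=CC(O)c1ccc(OCc2ccccc2)c(OC)c1
F14 | step 3 | (1R)-1-[4-(benzyloxy)-3-methoxyphenyl]prop-2-en-1-yl acetate | C=C[C@H](c1ccc(OCc2ccccc2)c(OC)c1)OC(C)=O
F15 | step 3 | (1R)-1-[4-(benzyloxy)-3-methoxyphenyl]prop-2-en-1-ol | C=C[C@H](c1ccc(OCc2ccccc2)c(OC)c1)O
F16 | step 3 | (1R)-1-[4-(benzyloxy)-3-methoxyphenyl]prop-2-en-1-yl allyl ether | C=C[C@H](c1ccc(OCc2ccccc2)c(OC)c1)OCC=C
A1 | alternative 1 | (S)-5-[(trityloxy)methyl]furan-2(5H)-one | O=C1C=C[C@@H](COC(c2ccccc2)(c2ccccc2)c2ccccc2)O1
A2 | alternative 1 | 2-[4-(benzyloxy)-3-methoxyphenyl]-1,3-dithiane | COc1cc(C2SCCCS2)ccc1OCc1ccccc1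
A3 | alternative 1 | 4-(benzyloxy)-3-methoxybenzyl bromide | COc1cc(CBr)ccc1OCc1ccccc1
A4 | alternative 1 | trans,trans α-(arylmethyl)-β-(2-aryl-1,3-dithian-2-yl)-γ-(trityloxymethyl)butyrolactone | O=C1[C@@H](Cc2ccc(OCc3ccccc3)c(OC)c2)[C@H](C2(c3ccc(OCc4ccccc4)c(OC)c3)SCCCS2)[C@@H](COC(c2ccccc2)(c2ccccc2)c2ccccc2)O1
A5 | alternative 2 | mono-(2R)-2-methylbutanoate of (2S,3S)-2,3-bis[4-(benzyloxy)-3-methoxybenzyl]butane-1,4-diol | CC[C@@H](C)C(=O)OC[C@@H](Cc1ccc(OCc2ccccc2)c(OC)c1)[C@H](Cc1ccc(OCc2ccccc2)c(OC)c1)CO
A6 | alternative 2 | O,O'-dibenzyl ether of the target | CC[C@@H](C)C(=O)OC[C@@H]1[C@H](Cc2ccc(OCc3ccccc3)c(OC)c2)CO[C@H]1c1ccc(OCc2ccccc2)c(OC)c1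
A7 | alternative 3 | (5R)-5-[(1R,2S,5R)-menthyloxy]furan-2(5H)-one | O=C1O[C@@H](O[C@@H]2C[C@H](C)CC[C@H]2C(C)C)C=C1
A8 | alternative 3 | [4-(benzyloxy)-3-methoxyphenyl]chloromethyl (trimethylsilyl)methyl ether (racemic) | COc1cc(C(Cl)OC[Si](C)(C)C)ccc1OCc1ccccc1
A9 | alternative 3 | cis-fused 2-aryl-oxolane menthyloxy lactone cycloadduct | O=C1O[C@@H](O[C@@H]3C[C@H](C)CC[C@H]3C(C)C)[C@@H]2CO[C@@H](c3ccc(OCc4ccccc4)c(OC)c3)[C@H]12
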